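Amounts first: this flask holds less substrate than the delta run, with the same gas phase and protic impurity, and I count in fractions of the substrate charged.

- delta: substrate 0.030 M; gas phase 2.9 mM (held); protic impurity 6 mM; run made earlier
- flask: substrate 0.020 M; gas phase 2.9 mM (held); protic impurity 6.00 mM; time 6.0 d

- delta (time / h: target / %, substrate / %): 6.00: 4.6, 70.1; 12.0: 8.1, 48.2; 20.0: 10.2, 29.3; 25.0: 10.9, 20.6; 30.0: 10.6, 14.7; 40.0: 11.2, 6.7

(each reading ± 0.5 percentage points)

- at the start none of the gas phase is in solution

1. the target standing at 6.0 d, as a percentage of the substrate charged
2. concentration of dissolved gas in solution at 6.0 d, in percent of saturation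

I replace the curve by its mean. The mean share, target standing per substrate consumed (a mean selectivity), reads 12.0 % at the last delta reading. The delta substrate halves in about 10.3 h, far shorter than the 6.0 d asked, so if this flask's substrate halves at about that pace, nearly all of its charge should be consumed, and I commit to 12.0 %. The error of using a mean shows in the first reading, whose share is 15.4 %, higher than the mean by 3.4 percentage points.

The forecast is higher than my figure: 13.5 % (from 11.5 % to 15.5 %) and 93 % of saturation, on the ground that “the 6 mM protic impurity looks like a consumed reagent”.

The flask gives 8.62 % and 94.2 %, so the forecast stands within the margins asked.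

    target ⇌ isomer of the product (K = 2.10, k = 0.0470 /h)
    dissolved gas ⇌ dormant form (K = 6.10, k = 0.0430 /h)
    substrate → side product (k = 0.0480 /h)
    substrate + dissolved gas → target (k = 13.0 /M/h)
    dissolved gas + protic impurity → quenched reagent (k = 46.0 /M/h)
    gas phase ⇌ dissolved gas, rate k6*(csat - [dissolved gas]) (kL = 0.300 /h)

The target in this flask ends 3.4 points below my reckoning. It stands at 11.9 % after 1.50 d, level with my reckoning from the mean share 12.0 %, and at 8.62 % after 6.00 d, beside 18.1 % of isomer of the product. So in this flask my reckoning lies near the standing at the earlier time, not at the time asked.

In the neighbour flask with 0.0024 M of protic impurity, 0 % of the substrate remains at 6.00 d, so the mean share, taken over unchanged from the delta run, gives 12.0 %. The computed neighbour flask holds 9.42 % of target at that time, which is 2.6 points lower.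

The earlier runs and the new flask come from a simulation for substances that don't exist, noise included.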